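Readings and results are simulated for an exercise.

A flask cannot stop for want of what it still holds: at the last reading of the zeta run 27.5% of the Q stands beside a flat E of 26.9%, so Q has not run out. Another 45.6% of the Q is in neither, so some unseen form holds it. Treat the flat stretch as a balance, then, and compare two times: the time a flask needs to reach its plateau and the time it is given.

| flask | Q | Z | temperature | remark | time |
|---|---|---|---|---|---|
| eta | 0.40 M | 0.32 M | 30 °C | run made earlier |  |
| zeta | 0.40 M | 0.74 M | 41 °C | run made earlier |  |
| winter | 0.40 M | 0.250 M |  | at 25 °C throughout | 20 h |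
| autumn | 0.40 M | 0.520 M |  | at 25 °C until 4.0 h, from then on at 45 °C | 20 h |

| run | time / h | E / % | Q / % |
|---|---|---|---|
| eta | 2.50 | 11.0 | 72.0 |
| eta | 5.00 | 17.6 | 63.0 |
| eta | 8.00 | 20.3 | 58.4 |
| eta | 10.0 | 22.0 | 56.9 |
| zeta | 1.00 | 22.6 | 41.5 |
| zeta | 2.50 | 26.5 | 27.2 |
| zeta | 4.00 | 27.0 | 28.0 |
| zeta | 5.00 | 26.9 | 27.5 |

(standard deviation of a reading: 1 percentage point)

- which one finishes higher in amount of E, in percent of the Q charged ("neither" within 2 percentage points) (winter / autumn / neither)
- amount of E at the end, in percent of the Q charged, winter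
- amount of E at the end, in percent of the Q charged, autumn

Take the last Q reading as the plateau and find from the first reading the time in which the gap to it falls to half. The readings give 1.65 h for eta and 0.421 h for zeta. Their ratio carries the difference in Z as well as in temperature. Scale it by degrees to 25 °C: this gives 3.07 h, the levelling time. At 45 °C the same scaling gives 0.256 h.

Winter gets 6.51 levelling times, and autumn far more after its change. Expect thermodynamic rather than kinetic control in both, and compare plateaus. Winter has less Z and a lower temperature than eta, so put its E under 22.0%. Autumn's Z lies between those of eta and zeta, though its last temperature is higher than both, so put its E, tentatively, between their last readings of 22.0% and 26.9%, above winter.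

The forecast, reading the stop differently from this reckoning, as “Z (or its activity) decays in first order”, gave autumn, with 19% for winter and 25% for autumn.

The flasks give 19.2% for winter and 23.3% for autumn.

    Q + Z ⇌ X (K = 2.10 L mol⁻¹, k = 0.00560 L mol⁻¹ min⁻¹, Ea = 85.0 kJ mol⁻¹, ΔH = 31.0 kJ mol⁻¹)
    X ⇌ E + L (K = 0.100 M, k = 0.00530 min⁻¹, Ea = 104 kJ mol⁻¹, ΔH = −26.0 kJ mol⁻¹)
    (constants at 25 °C)

In winter, Q + Z ⇌ X has a relaxation half-life of 2.42 h at the end, against 0.860 h for X ⇌ E + L, and over its 6.51 levelling times of 3.07 h Q comes to 65.9%, with 65.3% after 200 h. Autumn's 16.0 h at 45 °C are 62.4 levelling times of 0.256 h, and its E reads 23.3% at 10.0 h and 23.3% at 20.0 h.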